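**Plan**

1. Daucane numbering is used. C1 is the quaternary fusion carbon (it carries CH3). C2 and C3 are ring CH2, C4 carries the isopropyl group, C5 is the sp2 fusion carbon, C6 and C7 are CH2, C8 carries C14H2O, C9 is =CH and C10 is CH2. The hardest feature is the seven-membered ring closed onto the lone quaternary stereocentre C1, next to the tetrasubstituted C4=C5 bond.
2. Cuts: C14–O (vanillate, made last), then C4–iPr (cross-coupling), then C1–C10 and C7–C8 of the seven-membered ring together in one operation (formal [4+3]).
3. Enabling feature: in the seven-membered ring, C8=C9 and the sp2 carbon C5 are 1,4-related across C7H2, and C8 bears the oxidised carbon C14. Moving C4=C5 to C5=C6, with C4 as C=O, uncovers a cyclohepta-1,4-diene-1-carboxylate. That is the retron of a vinylcarbenoid/diene cyclopropanation–Cope cascade.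
4. Forward: the five-membered ring is bought (bromoenone 1 → ketal diene 3). Vinyldiazoacetate 7 supplies C8, C9, C10 and C14. The cascade closes first the cyclopropane C6–C7–C8 and then the seven-membered ring.
5. The enone C4(=O)–C5=C6 left by the cascade is the handle for the tetrasubstituted alkene. 1,4-Reduction with enolate triflation fixes C4=C5, and an iron-catalysed coupling adds isopropyl. Ester reduction and a protecting-group-free Mitsunobu esterification finish the route.
6. Stereochemistry: the chiral dirhodium catalyst sets the two cyclopropane centres. The boat Cope rearrangement transfers them to C1, and no later step touches C1.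

Key step: step 6

Assumption: the sense of induction of Rh2(DOSP)4 is taken from its established behaviour with monosubstituted alkenes, so the S catalyst should give cyclopropane 8 as drawn. If the vinyl group of 3 responded in the opposite sense, the equally available R catalyst would be used with no other change.

**Step 1**
Reactants: 1 2-bromo-3-methylcyclopent-2-en-1-one
Product: 2 6-bromo-7-methyl-1,4-dioxaspiro[4.4]non-6-ene
Conditions: HOCH2CH2OH, p-TsOH (cat.), benzene, reflux, Dean–Stark
Reagents that add atoms: ethylene glycol, OCCO
Why: Acid-catalysed ketalisation with azeotropic removal of water, in which the α-bromine keeps the double bond in place, masks the carbonyl group that would otherwise make the diene electron-poor and could trap the carbenoid of step 6 as a carbonyl ylide.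

**Step 2**
Reactants: 2 6-bromo-7-methyl-1,4-dioxaspiro[4.4]non-6-ene
Product: 3 6-ethenyl-7-methyl-1,4-dioxaspiro[4.4]non-6-ene
Conditions: Bu3SnCH=CH2, Pd(PPh3)4 (5 mol %), BHT (trace), PhMe, 100 °C
Reagents that add atoms: tributyl(vinyl)stannane, C=C[Sn](CCCC)(CCCC)CCCC
Why: Stille cross-coupling of the alkenyl bromide under neutral conditions leaves the ketal intact and should give the achiral semicyclic 1,3-diene C7=C6–C5=C1.

**Step 3**
Reactants: 4 methyl acetoacetate
Product: 5 methyl 2-diazo-3-oxobutanoate
Conditions: p-ABSA, Et3N, MeCN, 0 °C to rt
Reagents that add atoms: 4-acetamidobenzenesulfonyl azide (p-ABSA), CC(=O)Nc1ccc(cc1)S(=O)(=O)N=[N+]=[N-]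
Why: Regitz diazo transfer to the activated methylene group of a β-keto ester.

**Step 4**
Reactants: 5 methyl 2-diazo-3-oxobutanoate
Product: 6 methyl 2-diazo-3-hydroxybutanoate (racemic)
Conditions: NaBH4, MeOH, 0 °C
Reagents that add atoms: none
Why: Chemoselective borohydride reduction of the ketone beside an inert diazo ester, giving a racemic carbinol centre that is removed in step 5.

**Step 5**
Reactants: 6 methyl 2-diazo-3-hydroxybutanoate
Product: 7 methyl 2-diazobut-3-enoate
Conditions: POCl3, Et3N, CH2Cl2, 0 °C to rt; kept cold in hexanes and used at once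
Reagents that add atoms: none
Why: Dehydration by way of the dichlorophosphate and E2 elimination should give the vinyldiazoacetate, which is used immediately because it slowly closes to a pyrazole by 1,5-electrocyclisation.

**Step 6**
Reactants: 3 6-ethenyl-7-methyl-1,4-dioxaspiro[4.4]non-6-ene; 7 methyl 2-diazobut-3-enoate
Product: 9 methyl (8aR)-3,3-(ethane-1,2-diyldioxy)-8a-methyl-1,2,3,5,8,8a-hexahydroazulene-6-carboxylate, via cis-divinylcyclopropane 8 (not isolated)
Conditions: Rh2(S-DOSP)4 (1 mol %), hexanes, −20 °C to rt, slow addition of 7 to 3; then PhMe, 80 °C until 8 is consumed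
Reagents that add atoms: none
Why: Rh2(S-DOSP)4 takes N2 from 7, and the resulting donor/acceptor vinylcarbenoid adds in a concerted asynchronous [2+1] manner to the vinyl group C6=C7 of 3, closing the cyclopropane C6–C7–C8 of 8; 8 then undergoes a strain-releasing [3,3] shift (divinylcyclopropane–cycloheptadiene rearrangement) through the endo,endo boat, in which C6–C8 breaks and C1–C10 forms, so the seven-membered ring closes by ring enlargement in an overall formal [4+3] cycloaddition. The closest known reaction type is the enantioselective tandem cyclopropanation/Cope rearrangement of vinyldiazoacetates with 1,3-dienes, which is known for 1-vinyl-2-methylcycloalkenes and for acyclic 4,4-disubstituted dienes with formation of a quaternary carbon. The chiral pocket of the catalyst decides which face of the vinyl group is attacked and so fixes C6 and C8 of 8, and because the boat is the only geometry that gives two cis ring alkenes and the geometry of C1=C5 is locked by the five-membered ring (methyl inside, C2 outside), these two centres are erased while their information passes completely to the quaternary carbon C1, expected as R. The step needs site selectivity (vinyl versus ring alkene), secured because the bulky carbenoid cannot reach the tetrasubstituted C1=C5 bond, and cis diastereoselectivity, secured by the general preference for the alkene substituent to end up syn to the donor (vinyl) group and anti to the ester. Since the carbene carbon carries the ester, CO2Me must end on C8 next to C7H2 and C8=C9 must lie where the target has it, with no regiochemical alternative. The inside methyl group on C1 slows the Cope step, hence the final warming, and the ketal keeps the diene electron-rich.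

**Step 7**
Reactants: 9 methyl (8aR)-3,3-(ethane-1,2-diyldioxy)-8a-methyl-1,2,3,5,8,8a-hexahydroazulene-6-carboxylate
Product: 10 methyl (8aR)-8a-methyl-3-oxo-1,2,3,5,8,8a-hexahydroazulene-6-carboxylate
Conditions: PPTS (cat.), acetone/H2O, rt
Reagents that add atoms: water, O
Why: Mild acid hydrolysis of an allylic ketal through a stabilised allyl oxocarbenium ion should be fast enough to leave the methyl ester untouched and the skipped diene C5=C6/C8=C9 out of conjugation.

**Step 8**
Reactants: 10 methyl (8aR)-8a-methyl-3-oxo-1,2,3,5,8,8a-hexahydroazulene-6-carboxylate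
Product: 12 methyl (8aR)-8a-methyl-3-(trifluoromethylsulfonyloxy)-1,2,4,5,8,8a-hexahydroazulene-6-carboxylate, via lithium enolate 11 (not isolated)
Conditions: L-Selectride (1.05 equiv), THF, −78 °C; then Comins reagent, −78 to 0 °C
Reagents that add atoms: N-(5-chloropyridin-2-yl)bis(trifluoromethanesulfonimide) (Comins reagent), O=S(=O)(N(c1ccc(Cl)cn1)S(=O)(=O)C(F)(F)F)C(F)(F)F
Why: Conjugate hydride addition of the bulky borohydride to the s-cis enone, which is more electrophilic than the trisubstituted enoate, should give the C4=C5 enolate regiospecifically, and this enolate is O-sulfonylated before it can equilibrate (reductive enolate trapping).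

**Step 9**
Reactants: 12 methyl (8aR)-8a-methyl-3-(trifluoromethylsulfonyloxy)-1,2,4,5,8,8a-hexahydroazulene-6-carboxylate
Product: 13 methyl (8aR)-8a-methyl-3-(propan-2-yl)-1,2,4,5,8,8a-hexahydroazulene-6-carboxylate
Conditions: i-PrMgCl (1.5 equiv), Fe(acac)3 (10 mol %), THF/NMP, −30 °C
Reagents that add atoms: isopropylmagnesium chloride, CC(C)[Mg]Cl
Why: Iron-catalysed Kumada-type cross-coupling of an alkenyl triflate with a secondary alkyl Grignard reagent is much faster at low temperature than attack on the ester, and it keeps both the branched alkyl group and the position of the C4=C5 bond.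

**Step 10**
Reactants: 13 methyl (8aR)-8a-methyl-3-(propan-2-yl)-1,2,4,5,8,8a-hexahydroazulene-6-carboxylate
Product: 14 [(8aR)-8a-methyl-3-(propan-2-yl)-1,2,4,5,8,8a-hexahydroazulen-6-yl]methanol
Conditions: DIBAL-H (2.5 equiv), CH2Cl2, −78 °C; Rochelle salt work-up
Reagents that add atoms: none
Why: 1,2-Reduction of the conjugated ester with DIBAL-H should give the primary allylic alcohol while the two unactivated alkenes stay inert.

**Step 11**
Reactants: 14 [(8aR)-8a-methyl-3-(propan-2-yl)-1,2,4,5,8,8a-hexahydroazulen-6-yl]methanol; 15 vanillic acid (4-hydroxy-3-methoxybenzoic acid)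
Product: 16 [(8aR)-8a-methyl-3-(propan-2-yl)-1,2,4,5,8,8a-hexahydroazulen-6-yl]methyl 4-hydroxy-3-methoxybenzoate
Conditions: PPh3, DIAD, THF, 0 °C to rt
Reagents that add atoms: none
Why: In this Mitsunobu esterification only the carboxylic acid, not the much less acidic phenol, protonates the betaine and displaces the primary allylic alkoxyphosphonium group by SN2 at C14, so no phenol protection is needed and C1 is not involved.

**Compound list**

1 | 2-bromo-3-methylcyclopent-2-en-1-one | CC1=C(Br)C(=O)CC1 | starting material
2 | 6-bromo-7-methyl-1,4-dioxaspiro[4.4]non-6-ene | CC1=C(Br)C2(CC1)OCCO2 | intermediate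
3 | 6-ethenyl-7-methyl-1,4-dioxaspiro[4.4]non-6-ene | C=CC1=C(C)CCC12OCCO2 | intermediate
4 | methyl acetoacetate | COC(=O)CC(C)=O | starting material
5 | methyl 2-diazo-3-oxobutanoate | COC(=O)C(=[N+]=[N-])C(C)=O | intermediate
6 | methyl 2-diazo-3-hydroxybutanoate (racemic) | COC(=O)C(=[N+]=[N-])C(C)O | intermediate
7 | methyl 2-diazobut-3-enoate | COC(=O)C(=[N+]=[N-])C=C | intermediate
8 | methyl (1S,2S)-1-ethenyl-2-(7-methyl-1,4-dioxaspiro[4.4]non-6-en-6-yl)cyclopropane-1-carboxylate (the two alkenyl groups cis) | COC(=O)[C@]1(C=C)C[C@H]1C2=C(C)CCC23OCCO3 | intermediate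
9 | methyl (8aR)-3,3-(ethane-1,2-diyldioxy)-8a-methyl-1,2,3,5,8,8a-hexahydroazulene-6-carboxylate | COC(=O)C1=CC[C@@]2(C)CCC3(OCCO3)C2=CC1 | intermediate
10 | methyl (8aR)-8a-methyl-3-oxo-1,2,3,5,8,8a-hexahydroazulene-6-carboxylate | COC(=O)C1=CC[C@@]2(C)CCC(=O)C2=CC1 | intermediate
11 | lithium (8aR)-6-(methoxycarbonyl)-8a-methyl-1,2,4,5,8,8a-hexahydroazulen-3-olate | COC(=O)C1=CC[C@@]2(C)CCC([O-])=C2CC1.[Li+] | intermediate
12 | methyl (8aR)-8a-methyl-3-(trifluoromethylsulfonyloxy)-1,2,4,5,8,8a-hexahydroazulene-6-carboxylate | COC(=O)C1=CC[C@@]2(C)CCC(OS(=O)(=O)C(F)(F)F)=C2CC1 | intermediate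
13 | methyl (8aR)-8a-methyl-3-(propan-2-yl)-1,2,4,5,8,8a-hexahydroazulene-6-carboxylate | COC(=O)C1=CC[C@@]2(C)CCC(C(C)C)=C2CC1 | intermediate
14 | [(8aR)-8a-methyl-3-(propan-2-yl)-1,2,4,5,8,8a-hexahydroazulen-6-yl]methanol | OCC1=CC[C@@]2(C)CCC(C(C)C)=C2CC1 | intermediate
15 | vanillic acid | COc1cc(C(=O)O)ccc1O | starting material
16 | [(8aR)-8a-methyl-3-(propan-2-yl)-1,2,4,5,8,8a-hexahydroazulen-6-yl]methyl 4-hydroxy-3-methoxybenzoate (CNP0327126.2) | COc1cc(C(=O)OCC2=CC[C@@]3(C)CCC(C(C)C)=C3CC2)ccc1O | target

**Step count**

- Total step count: 11.
- Longest linear sequence: 9 steps (4 → 16, steps 3 to 11). The branch from 1 runs over 8 steps.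

**Steps most likely to fail**

**Step 6 (key step).**
- Risk: facial discrimination by the catalyst may be incomplete at the crowded vinyl group. A slow Cope step may also let 8 isomerise thermally by reversible ring opening and lose enantiopurity.
- Fallback: stereocontrol is moved to a covalently bound C2-symmetric auxiliary, so that any stereochemical leak becomes a separable diastereomer. The fallback sets out from 1. Ketalisation with threo-butane-2,3-diol (the enantiomer that delivers the 8aR product) gives the bromo ketal F1, and Stille vinylation gives the diene F2. The same cascade with 7 passes through the cis-divinylcyclopropane F3 to the cycloheptadiene ketal F4. The C1 epimer is removed by chromatography or crystallisation. PPTS hydrolysis then comes back to the route at 10.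

**Step 8.**
- Risk: the hydride may attack the carbonyl carbon (1,2) instead of C6, the enoate may be reduced in competition, or the enolate may exchange protons before it is trapped.
- Fallback: the C–C bond is made first and the reduction comes second. The fallback sets out from 10. Isopropylcerium dichloride (i-PrMgCl, dried CeCl3, THF, −78 °C) should add 1,2 to the ketone only and give the tertiary allylic alcohol F5, of which either C4 epimer serves. Ionic hydrogenation (Et3SiH, CF3CO2H, CH2Cl2, −40 °C) ionises it to the C4–C5–C6 allyl cation. This cation should take hydride at the less hindered terminus C6 and so place the double bond at C4=C5. The fallback comes back at 13 and bypasses 12.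

**Step 9.**
- Risk: coupling may be slow at the fully substituted alkenyl triflate, so that β-hydride transfer (simple reduction of the triflate) or Grignard attack on the ester takes over.
- Fallback: an sp2–sp2 coupling is followed by a site-selective hydrogenation. The fallback sets out from 12. Suzuki–Miyaura coupling with isopropenylboronic acid pinacol ester (Pd(dppf)Cl2, K3PO4, dioxane/H2O, 60 °C) gives the isopropenyl diene F6. Hydrogenation with RhCl(PPh3)3 (H2, 1 atm, benzene/EtOH) should saturate only the 1,1-disubstituted bond. The fallback comes back at 13.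

**Further compounds**

F1 | step 6 | trans-6-bromo-2,3,7-trimethyl-1,4-dioxaspiro[4.4]non-6-ene (one enantiomer; structures F1 to F4 do not show the hand of the auxiliary) | CC1=C(Br)C2(CC1)OC(C)C(C)O2
F2 | step 6 | trans-6-ethenyl-2,3,7-trimethyl-1,4-dioxaspiro[4.4]non-6-ene | C=CC1=C(C)CCC12OC(C)C(C)O2
F3 | step 6 | methyl (1S,2S)-1-ethenyl-2-(trans-2,3,7-trimethyl-1,4-dioxaspiro[4.4]non-6-en-6-yl)cyclopropane-1-carboxylate | COC(=O)[C@]1(C=C)C[C@H]1C2=C(C)CCC23OC(C)C(C)O3
F4 | step 6 | threo-butane-2,3-diyl ketal of methyl (8aR)-8a-methyl-3-oxo-1,2,3,5,8,8a-hexahydroazulene-6-carboxylate | COC(=O)C1=CC[C@@]2(C)CCC3(OC(C)C(C)O3)C2=CC1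
F5 | step 8 | methyl (8aR)-3-hydroxy-8a-methyl-3-(propan-2-yl)-1,2,3,5,8,8a-hexahydroazulene-6-carboxylate (C3 epimers, centre removed in the next operation) | COC(=O)C1=CC[C@@]2(C)CCC(O)(C(C)C)C2=CC1
F6 | step 9 | methyl (8aR)-8a-methyl-3-(prop-1-en-2-yl)-1,2,4,5,8,8a-hexahydroazulene-6-carboxylate | COC(=O)C1=CC[C@@]2(C)CCC(C(C)=C)=C2CC1
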